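# Proposed synthesis of CNP0169789.1: (2S)-2-{3-[5,7-dihydroxy-2-(4-hydroxyphenyl)-4-oxo-4H-chromen-8-yl]-4-methoxyphenyl}-5-hydroxy-7-methoxychroman-4-one (19)

## Analysis of the target

The target 19 is a carbon–carbon linked biflavonoid. One half is a (2S)-5-hydroxy-7-methoxyflavanone; its ring B (a 4'-methoxyphenyl ring) carries at C3' the C8 carbon of a 5,7,4'-trihydroxyflavone. The only stereocentre is C2 of the flavanone. It bears the ring oxygen and lies β to the C4 ketone, so base (or strong acid) can erase it by retro-oxa-Michael opening to the 2'-hydroxychalcone, and its benzylic C2–O1 bond can be cleaved by over-reduction. Four phenols must end free while two methyl ethers (flavanone O7 and ring B O4') stay, so every oxygen that is masked on the way needs a group that comes off without touching a methyl ether. The flavone pyranone does not survive hot alkali, and strong acid can move an aryl group of a 5-hydroxyflavone from C8 to C6 (Wessely–Moser rearrangement). The hard bond is the biaryl C3'–C8: it has three ortho substituents, joins two electron-rich rings, and must sit on C8 and not on the almost equivalent C6 of a phloroglucinol ring. The strategy rests on the fact that flavone ring A is a phloroglucinol ring in which the aryl-bearing C8 is the neighbour of C8a, the carbon that carries pyranone O1. Bonds C8–C8a and C4a–C5 can therefore be made by annulating a four-carbon chain C5–C6–C7–C8, with ring B already on C8, onto C6 and C5 of a finished 4-pyranone.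

## Retrosynthetic reasoning

**19 from 18.** The last step only frees phenols. Flavanone O5 and flavone O4' carry benzyl groups and flavone O7 a benzyloxymethyl (BOM) group in 18, so one neutral hydrogenolysis should finish the synthesis without base or acid near C2. The chelated flavone O5–H is left free throughout.

**18 from 17 (O1–C2).** Cutting the ring C ether bond leads to the 2'-hydroxychalcone 17. The cut is placed here because it makes the stereocentre in the last skeleton-forming step, after all strongly basic chemistry. The forward reaction has to add the phenol oxygen to one face of the enone β-carbon under a chiral bifunctional catalyst.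

**17 from 14 and 16 (Cα=Cβ).** The enone double bond is cut into the aryl aldehyde 14 and the methyl ketone 16. This is the convergent join of the two flavonoid halves. Ring A of the flavanone comes ready-made, with the methyl ether on the right oxygen, from 15 by one benzylation to 16.

**14 from 13.** The aldehyde must be masked while strong bases are used, so 14 is traced to the cyclic acetal 13.

**13 from 7 and 11 (flavone C8–C8a and C4a–C5).** Removing C5–C8 of flavone ring A leaves the 4-pyranone 11, which already holds O1 and the C2 aryl group, and a four-carbon ester 7 with ring B on its terminal carbon.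
- Gain: the hindered biaryl bond becomes the ordinary aryl–CH2 bond of an arylacetic acid. No cross-coupling and no regioselective halogenation of a phloroglucinol ring is needed, and C8 is fixed by construction because O1 is in place before the benzene ring exists.
- Task of the forward step: join the γ-carbon of the dienolate of 7 to the pyranone carbon that bears a leaving group, close the ring by Claisen condensation on the ester, and aromatise.
- Requirement on 11: a leaving group at C6. Methylthio is chosen.
- Requirement on 7: the enol oxygen needs a group that can be put on by O-alkylation of a β-ketoester and removed by hydrogenolysis. A benzyl halide would alkylate carbon; a hard chloromethyl ether alkylates oxygen, hence BOM.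

**7 from 1 (via 6, 4, 3, 2).** The enol ether 7 is the O-alkylation product of β-ketoester 6. Ketoester 6 is the two-carbon homologue of arylacetic acid 4, made under non-acidic conditions because of the acetal. Acid 4 comes from ester 1 by formylation para to the methoxy group (2), acetalisation (3) and saponification.

**11 from 8 (via 9).** The pyranone is cut at O1–C6 and at the C5–C6 side chain. It comes from the aryl 1,3-diketone 9 by thiocarbonylation of its dianion at the terminal carbon, double S-methylation (10) and ring closure through the enol oxygen. Diketone 9 is the Claisen product of ketone 8.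

## Alternatives that were turned down

All three alternatives operate on the flavanone half and presuppose an 8-arylflavone aldehyde of the type of 14. None of them makes the biaryl bond.

**Alternative 1:** ring A of the flavanone built from a masked polyketide.
- Disconnection: flavanone C4a–C8a, traced to the 4-hydroxy-2-pyrone A1, whose C6 carries the 2-oxo-4-arylbut-3-enyl chain.
- Forward key step: Mg(OCH3)2 in methanol opens the lactone of A1 to a cinnamoyl triketo ester. On the magnesium template the methylene next to the cinnamoyl ketone acylates itself with the ester carbon, closing and aromatising ring A to the 2',4',6'-trihydroxychalcone A2.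
- For it: it is biomimetic and makes ring A and the chalcone in one operation. A2 is symmetrical, so either ortho hydroxyl can close ring C.
- Against it:
  - It builds the one ring of 19 that can be bought intact and correctly methylated (15).
  - A2 has three free hydroxyls, so the O7 methyl ether must be put on selectively afterwards.
  - A 2',6'-dihydroxychalcone closes to the flavanone by itself and without facial control, so C2 would form racemic unless further protection steps are added.
  - The triketo ester can also close by aldol condensation to a resorcylate, and methoxide can add to the enone.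
- Comparison: A1 is no shorter to reach than 17. The chosen strategy spends its ring construction on flavone ring A, where it creates the biaryl bond and its regiochemistry.

**Alternative 2:** ester-activated asymmetric oxa-Michael closure of ring C.
- Disconnection: flavanone O1–C2, on the alkylidene β-ketoester A3 (the chalcone with a tert-butyl ester on the α-carbon).
- Forward key step: a cinchona alkaloid thiourea delivers the ring A phenol to the benzylidene carbon of A3, giving the (2S)-2,3-trans flavanone 3-ester A4. The ester is removed later by acid-induced decarboxylation.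
- For it: the second carbonyl makes the acceptor more electrophilic and gives the thiourea a two-point binding site. The closure can run cold, where the uncatalysed and reverse reactions are slow. On enantiocontrol at C2 this is stronger than step 12 of the chosen route, which cyclises the unactivated chalcone 17.
- Against it: two more steps (the tert-butyl β-ketoester, and a decarboxylation in warm acid that the protecting groups and C2 must survive), and a Knoevenagel condensation between a hindered ketoester and a hindered aldehyde.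
- Comparison: it answers the stereocentre, not the biaryl, so it rivals only the endgame. The chosen route offers two steps fewer and no late acid, and keeps this activation as the fallback for step 12.

**Alternative 3:** ring C closed by intramolecular aryl ether formation.
- Disconnection: flavanone O1–C8a, traced to the bromo 1,3-diol A5.
- Forward key step: under CuI, a phenanthroline ligand and Cs2CO3, the ring B carbinol oxygen of A5 displaces the bromide on ring A. The C2–O bond is not touched, so C2 is retained, and the product is the (2S)-2,4-trans flavan-4-ol A6. The C4 alcohol is oxidised afterwards.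
- For it: C2 is set as a carbinol by reliable asymmetric reduction or aldol chemistry and never passes through a reversible conjugate addition. The C4 hydroxyl cannot compete, since it would form a four-membered ring. On stereochemical security this is stronger than both the chosen endgame and alternative 2.
- Against it:
  - It needs a brominated ring A ketone that is not a bought pattern.
  - It needs a second stereocentre that is erased again by oxidation.
  - The copper coupling is on an electron-rich aryl bromide beside a branched ortho substituent.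
  - An extra oxidation is needed, after which C2 is as labile as in any route.
  - Several more steps overall.
- Comparison: the chosen route reaches the protected flavanone 18 from 14 in two steps and puts its novelty into the bond that none of the alternatives addresses.

Key step: step 8

## Route

Assumption: methyl 2-(2-methoxyphenyl)acetate (1) is bought; otherwise it is one Fischer esterification from 2-methoxyphenylacetic acid.

Assumption: of the two pseudoenantiomeric cinchona thioureas, the quinidine-derived one is taken to give the 2S flavanone; if the sense is the opposite, the quinine-derived catalyst is used in step 12 with nothing else changed.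

Step 1
Reactants: 1 methyl 2-(2-methoxyphenyl)acetate
Product: 2 methyl 2-(5-formyl-2-methoxyphenyl)acetate
Conditions: Cl2CHOCH3, TiCl4, CH2Cl2, −10 to 0 °C; ice water
Reagents that add atoms: dichloromethyl methyl ether, COC(Cl)Cl; water, O
Why: Rieche formylation; the methoxy group directs the electrophile to its para position, which is also the less hindered of the two activated sites, and the ester is inert to TiCl4 at this temperature.

Step 2
Reactants: 2 methyl 2-(5-formyl-2-methoxyphenyl)acetate
Product: 3 methyl 2-[5-(1,3-dioxolan-2-yl)-2-methoxyphenyl]acetate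
Conditions: HOCH2CH2OH, p-TsOH (cat.), toluene, reflux, Dean–Stark
Reagents that add atoms: ethylene glycol, OCCO
Why: Acid-catalysed acetalisation with azeotropic removal of water masks the aldehyde against the enolates and amide bases to come; any glycol ester formed by transesterification is cleaved in step 3 along with the methyl ester.

Step 3
Reactants: 3 methyl 2-[5-(1,3-dioxolan-2-yl)-2-methoxyphenyl]acetate
Product: 4 2-[5-(1,3-dioxolan-2-yl)-2-methoxyphenyl]acetic acid
Conditions: LiOH, THF/MeOH/H2O, rt; AcOH to pH 5, 0 °C, immediate extraction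
Reagents that add atoms: lithium hydroxide, [Li+].[OH-]
Why: Saponification; the acetal is stable to base, and acidification is taken only to pH 5 in the cold because the dioxolane of an electron-rich benzaldehyde is acid-labile.

Step 4
Reactants: 4 2-[5-(1,3-dioxolan-2-yl)-2-methoxyphenyl]acetic acid
Product: 6 methyl 4-[5-(1,3-dioxolan-2-yl)-2-methoxyphenyl]-3-oxobutanoate, via acyl imidazolide 5 (not isolated)
Conditions: CDI, THF, rt; then KO2CCH2CO2CH3, MgCl2, Et3N, MeCN, rt to 40 °C; cold aq. citric acid
Reagents that add atoms: potassium methyl malonate, COC(=O)CC(=O)[O-].[K+]; N,N'-carbonyldiimidazole, O=C(n1ccnc1)n1ccnc1 (its imidazole ring is found in 5 only)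
Why: Masamune-type homologation: the acyl imidazolide 5 C-acylates the magnesium enolate of the malonate half ester and the adduct loses CO2 to give the β-ketoester; the medium stays neutral to mildly basic, which is why it is preferred for this acetal over an acid chloride or an acyl Meldrum's acid.

Step 5
Reactants: 6 methyl 4-[5-(1,3-dioxolan-2-yl)-2-methoxyphenyl]-3-oxobutanoate
Product: 7 methyl (E)-3-(benzyloxymethoxy)-4-[5-(1,3-dioxolan-2-yl)-2-methoxyphenyl]but-2-enoate
Conditions: KN(SiMe3)2, 18-crown-6, THF, −78 °C; BnOCH2Cl, −78 to 0 °C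
Reagents that add atoms: benzyl chloromethyl ether, ClCOCc1ccccc1
Why: O-alkylation of a dissociated potassium enolate by a hard α-chloro ether (a benzyl halide would alkylate carbon); the non-chelated enolate should give mainly the (E) enol ether, which is also the more stable isomer and the one that holds the ester cis to the CH2Ar carbon, and any (Z) isomer is removed by chromatography.

Step 6
Reactants: 8 1-[4-(benzyloxy)phenyl]ethan-1-one
Product: 9 1-[4-(benzyloxy)phenyl]butane-1,3-dione
Conditions: NaH, EtOAc, THF, reflux; aq. HCl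
Reagents that add atoms: ethyl acetate, CCOC(C)=O
Why: Crossed Claisen condensation of the ketone enolate with ethyl acetate, driven to completion by formation of the diketonate.

Step 7
Reactants: 9 1-[4-(benzyloxy)phenyl]butane-1,3-dione
Product: 11 2-[4-(benzyloxy)phenyl]-6-(methylthio)-4H-pyran-4-one, via ketene dithioacetal 10 (not isolated)
Conditions: LiN(i-Pr)2 (2.1 equiv), THF, −78 to 0 °C; CS2, −78 °C; LiN(i-Pr)2 (1.0 equiv); CH3I (2.05 equiv), 0 °C to rt; then AcOH, 60 °C
Reagents that add atoms: carbon disulfide, S=C=S; iodomethane, CI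
Why: The 1,3-diketone dianion reacts with CS2 at its terminal carbon, and a third equivalent of base with two S-methylations gives the ketene dithioacetal 10 (sulfur is far more nucleophilic than the remaining diketonate); the enol oxygen of the aryl ketone then adds to the bis(methylthio) carbon and methanethiol is lost (addition–elimination), the same closure by which 2-(methylthio)chromones form from 2'-hydroxyaryl ketene dithioacetals.

Step 8
Reactants: 7 methyl (E)-3-(benzyloxymethoxy)-4-[5-(1,3-dioxolan-2-yl)-2-methoxyphenyl]but-2-enoate; 11 2-[4-(benzyloxy)phenyl]-6-(methylthio)-4H-pyran-4-one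
Product: 13 2-[4-(benzyloxy)phenyl]-7-(benzyloxymethoxy)-8-[5-(1,3-dioxolan-2-yl)-2-methoxyphenyl]-5-hydroxy-4H-chromen-4-one, via substitution product 12 (not isolated)
Conditions: 7, LiN(i-Pr)2 (2.5 equiv), THF, −78 °C; then 11, −78 °C to rt; AcOH
Reagents that add atoms: none
Why: Proposed new method: lithium diisopropylamide removes the benzylic γ-proton of 7 (acidified by the aryl group and the vinylogous ester) to give a lithium dienolate, whose γ-carbon adds to C6 of 11, the pyranone carbon that bears the methylthio group; loss of methanethiolate gives 12, whose doubly activated methine is deprotonated again by the excess base. In that anion the charge is relayed to pyranone C5, which attacks the ester carbonyl held cis on the (E) enol ether in a 6-(enolexo)-exo-trig Claisen closure that forms the carbocycle; loss of methoxide and tautomerisation of the cyclohexadienone give the phenol, and the product is the same if the thiolate leaves only after the ring has closed. The closest known reaction type is the Staunton–Weinreb annulation, in which a benzylic ester anion adds to a β-alkoxy enone or pyranone and closes by Claisen condensation; new here is an acyclic 3-alkoxybutenoate dienolate as the donor, so that a whole benzene ring is made. No stereocentre is formed. The step needs γ- and not α-attack of the dienolate, which lithium dienolates of 3-alkoxybut-2-enoates usually show and which alone can lead on to an aromatic ring. It also needs attack at C6 and not C2 of 11, which is secured because only C6 carries a leaving group while addition at the aryl-bearing C2 is hindered and reversible. Because O1 and C8a exist before the benzene ring does, the aryl group can only end up on C8, and the new C5 hydroxyl is free while O7 stays protected.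

Step 9
Reactants: 13 2-[4-(benzyloxy)phenyl]-7-(benzyloxymethoxy)-8-[5-(1,3-dioxolan-2-yl)-2-methoxyphenyl]-5-hydroxy-4H-chromen-4-one
Product: 14 3-{2-[4-(benzyloxy)phenyl]-7-(benzyloxymethoxy)-5-hydroxy-4-oxo-4H-chromen-8-yl}-4-methoxybenzaldehyde
Conditions: PPTS, acetone/H2O, 40 °C
Reagents that add atoms: water, O
Why: Mild acid-catalysed acetal hydrolysis; the dioxolane of a para-alkoxybenzaldehyde is far more labile than the phenolic BOM formal, and the weak acid is too mild for a Wessely–Moser shift of the C8 aryl group.

Step 10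
Reactants: 15 1-(2,6-dihydroxy-4-methoxyphenyl)ethan-1-one
Product: 16 1-[2-(benzyloxy)-6-hydroxy-4-methoxyphenyl]ethan-1-one
Conditions: BnBr (1.05 equiv), K2CO3, acetone, reflux
Reagents that add atoms: benzyl bromide, BrCc1ccccc1
Why: Williamson etherification; the two hydroxyls are equivalent, and after the first alkylation the remaining one is locked in a hydrogen bond to the ketone and reacts much more slowly, so the monoether should predominate.

Step 11
Reactants: 14 3-{2-[4-(benzyloxy)phenyl]-7-(benzyloxymethoxy)-5-hydroxy-4-oxo-4H-chromen-8-yl}-4-methoxybenzaldehyde; 16 1-[2-(benzyloxy)-6-hydroxy-4-methoxyphenyl]ethan-1-one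
Product: 17 (E)-1-[2-(benzyloxy)-6-hydroxy-4-methoxyphenyl]-3-(3-{2-[4-(benzyloxy)phenyl]-7-(benzyloxymethoxy)-5-hydroxy-4-oxo-4H-chromen-8-yl}-4-methoxyphenyl)prop-2-en-1-one
Conditions: KOH (aq., excess), EtOH/THF, 0 °C to rt; cold dil. HCl to pH 6
Reagents that add atoms: none
Why: Claisen–Schmidt condensation of a non-enolisable aldehyde with the methyl ketone, the (E) enone arising from E1cB dehydration; the chalcone phenolate stays open in strong base, and room temperature spares the flavone pyranone.

Step 12
Reactants: 17 (E)-1-[2-(benzyloxy)-6-hydroxy-4-methoxyphenyl]-3-(3-{2-[4-(benzyloxy)phenyl]-7-(benzyloxymethoxy)-5-hydroxy-4-oxo-4H-chromen-8-yl}-4-methoxyphenyl)prop-2-en-1-one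
Product: 18 (2S)-5-(benzyloxy)-2-(3-{2-[4-(benzyloxy)phenyl]-7-(benzyloxymethoxy)-5-hydroxy-4-oxo-4H-chromen-8-yl}-4-methoxyphenyl)-7-methoxychroman-4-one
Conditions: 3,5-bis(trifluoromethyl)phenyl thiourea of 9-amino-9-deoxy-epi-quinidine (20 mol %), toluene, 4 Å MS, rt
Reagents that add atoms: none
Why: Organocatalytic intramolecular oxa-Michael addition (6-endo-trig): the quinuclidine nitrogen activates the 2'-phenol while the thiourea binds the enone carbonyl, so that the oxygen adds to one face of the β-carbon and the catalyst sets C2 as S; the 6'-benzyloxy group twists the aryl ketone and shifts the equilibrium to the flavanone.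

Step 13
Reactants: 18 (2S)-5-(benzyloxy)-2-(3-{2-[4-(benzyloxy)phenyl]-7-(benzyloxymethoxy)-5-hydroxy-4-oxo-4H-chromen-8-yl}-4-methoxyphenyl)-7-methoxychroman-4-one
Product: 19 (2S)-2-{3-[5,7-dihydroxy-2-(4-hydroxyphenyl)-4-oxo-4H-chromen-8-yl]-4-methoxyphenyl}-5-hydroxy-7-methoxychroman-4-one
Conditions: H2 (1 atm), Pd/C, EtOAc/MeOH, rt
Reagents that add atoms: none
Why: Hydrogenolysis of the two benzyl ethers and of the BOM group, whose hemiformal loses formaldehyde; the neutral medium should not open the flavanone, so C2 stays S, and the methyl ethers are untouched.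

## Compound list

1 | methyl 2-(2-methoxyphenyl)acetate | COC(=O)Cc1ccccc1OC | starting material
2 | methyl 2-(5-formyl-2-methoxyphenyl)acetate | COC(=O)Cc1cc(C=O)ccc1OC | intermediate
3 | methyl 2-[5-(1,3-dioxolan-2-yl)-2-methoxyphenyl]acetate | COC(=O)Cc1cc(C2OCCO2)ccc1OC | intermediate
4 | 2-[5-(1,3-dioxolan-2-yl)-2-methoxyphenyl]acetic acid | OC(=O)Cc1cc(C2OCCO2)ccc1OC | intermediate
5 | 2-[5-(1,3-dioxolan-2-yl)-2-methoxyphenyl]-1-(1H-imidazol-1-yl)ethan-1-one (acyl imidazolide) | O=C(Cc1cc(C2OCCO2)ccc1OC)n1ccnc1 | intermediate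
6 | methyl 4-[5-(1,3-dioxolan-2-yl)-2-methoxyphenyl]-3-oxobutanoate | COC(=O)CC(=O)Cc1cc(C2OCCO2)ccc1OC | intermediate
7 | methyl (E)-3-(benzyloxymethoxy)-4-[5-(1,3-dioxolan-2-yl)-2-methoxyphenyl]but-2-enoate | COC(=O)/C=C(/OCOCc1ccccc1)Cc1cc(C2OCCO2)ccc1OC | intermediate
8 | 1-[4-(benzyloxy)phenyl]ethan-1-one | CC(=O)c1ccc(OCc2ccccc2)cc1 | starting material
9 | 1-[4-(benzyloxy)phenyl]butane-1,3-dione | CC(=O)CC(=O)c1ccc(OCc2ccccc2)cc1 | intermediate
10 | 1-[4-(benzyloxy)phenyl]-5,5-bis(methylthio)pent-4-ene-1,3-dione (ketene dithioacetal) | CSC(SC)=CC(=O)CC(=O)c1ccc(OCc2ccccc2)cc1 | intermediate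
11 | 2-[4-(benzyloxy)phenyl]-6-(methylthio)-4H-pyran-4-one | CSc1cc(=O)cc(-c2ccc(OCc3ccccc3)cc2)o1 | intermediate
12 | methyl (E)-3-(benzyloxymethoxy)-4-{6-[4-(benzyloxy)phenyl]-4-oxo-4H-pyran-2-yl}-4-[5-(1,3-dioxolan-2-yl)-2-methoxyphenyl]but-2-enoate (racemic at C4) | COC(=O)/C=C(/OCOCc1ccccc1)C(c1cc(C2OCCO2)ccc1OC)c1cc(=O)cc(-c2ccc(OCc3ccccc3)cc2)o1 | intermediate
13 | 2-[4-(benzyloxy)phenyl]-7-(benzyloxymethoxy)-8-[5-(1,3-dioxolan-2-yl)-2-methoxyphenyl]-5-hydroxy-4H-chromen-4-one | O=c1cc(-c2ccc(OCc3ccccc3)cc2)oc2c(-c3cc(C4OCCO4)ccc3OC)c(OCOCc3ccccc3)cc(O)c12 | intermediate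
14 | 3-{2-[4-(benzyloxy)phenyl]-7-(benzyloxymethoxy)-5-hydroxy-4-oxo-4H-chromen-8-yl}-4-methoxybenzaldehyde | O=Cc1ccc(OC)c(-c2c(OCOCc3ccccc3)cc(O)c3c(=O)cc(-c4ccc(OCc5ccccc5)cc4)oc23)c1 | intermediate
15 | 1-(2,6-dihydroxy-4-methoxyphenyl)ethan-1-one | CC(=O)c1c(O)cc(OC)cc1O | starting material
16 | 1-[2-(benzyloxy)-6-hydroxy-4-methoxyphenyl]ethan-1-one | CC(=O)c1c(O)cc(OC)cc1OCc1ccccc1 | intermediate
17 | (E)-1-[2-(benzyloxy)-6-hydroxy-4-methoxyphenyl]-3-(3-{2-[4-(benzyloxy)phenyl]-7-(benzyloxymethoxy)-5-hydroxy-4-oxo-4H-chromen-8-yl}-4-methoxyphenyl)prop-2-en-1-one | COc1cc(O)c(C(=O)/C=C/c2ccc(OC)c(-c3c(OCOCc4ccccc4)cc(O)c4c(=O)cc(-c5ccc(OCc6ccccc6)cc5)oc34)c2)c(OCc2ccccc2)c1 | intermediate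
18 | (2S)-5-(benzyloxy)-2-(3-{2-[4-(benzyloxy)phenyl]-7-(benzyloxymethoxy)-5-hydroxy-4-oxo-4H-chromen-8-yl}-4-methoxyphenyl)-7-methoxychroman-4-one | COc1cc(OCc2ccccc2)c2c(c1)O[C@H](c1ccc(OC)c(-c3c(OCOCc4ccccc4)cc(O)c4c(=O)cc(-c5ccc(OCc6ccccc6)cc5)oc34)c1)CC2=O | intermediate
19 | (2S)-2-{3-[5,7-dihydroxy-2-(4-hydroxyphenyl)-4-oxo-4H-chromen-8-yl]-4-methoxyphenyl}-5-hydroxy-7-methoxychroman-4-one | COc1cc(O)c2c(c1)O[C@H](c1ccc(OC)c(-c3c(O)cc(O)c4c(=O)cc(-c5ccc(O)cc5)oc34)c1)CC2=O | target

## Step count and risk

Total: 13 steps. Longest linear sequence: 10 steps (steps 1, 2, 3, 4, 5, 8, 9, 11, 12, 13); the pyranone (steps 6, 7) and the ketone 16 (step 10) are side branches.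

**Step 8 (key step).**
- What may go wrong: α-attack of the dienolate on the pyranone; proton transfer from 12 to unreacted dienolate that stalls the sequence before ring closure; slow C–C bond formation at a carbon flanked by an ortho-substituted aryl group.
- Fallback (known chemistry, biaryl by cross-coupling): it sets out from 8 and comes back to the route at 19.
  - Carboxylation of 8 (NaH, dimethyl carbonate) gives methyl 3-[4-(benzyloxy)phenyl]-3-oxopropanoate F1.
  - Heating F1 with phloroglucinol without solvent at about 220 °C gives 2-[4-(benzyloxy)phenyl]-5,7-dihydroxy-4H-chromen-4-one F2.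
  - Benzyl bromide and K2CO3 in DMF at 70 °C give 5,7-bis(benzyloxy)-2-[4-(benzyloxy)phenyl]-4H-chromen-4-one F3.
  - Iodination with N-iodosuccinimide and a little CF3CO2H, expected at C8 once O5 is alkylated, gives 5,7-bis(benzyloxy)-2-[4-(benzyloxy)phenyl]-8-iodo-4H-chromen-4-one F4.
  - Suzuki–Miyaura coupling of F4 with bought 5-formyl-2-methoxyphenylboronic acid (Pd(PPh3)4, a zerovalent palladium complex, K2CO3, DME/H2O, 90 °C) gives 3-{5,7-bis(benzyloxy)-2-[4-(benzyloxy)phenyl]-4-oxo-4H-chromen-8-yl}-4-methoxybenzaldehyde F5.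
  - F5 and 16 under the conditions of step 11 give the tri-O-benzyl chalcone F6.
  - The conditions of step 12 close F6 to the (2S)-flavanone F7.
  - Hydrogenolysis as in step 13 removes four benzyl groups to give 19.
- Cost of the fallback: regiochemistry then rests on the iodination and the hindered coupling instead of on construction.

**Step 12.**
- What may go wrong: poor facial selectivity in the closure of an unactivated chalcone, and erosion of the enantiomeric purity through the reverse reaction on the basic catalyst.
- Fallback (activation by a C3 ester): it sets out from 16 and 14 and comes back at 19.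
  - The dilithium salt of 16 (LiN(SiMe3)2) is C-acylated with di-tert-butyl dicarbonate to tert-butyl 3-[2-(benzyloxy)-6-hydroxy-4-methoxyphenyl]-3-oxopropanoate F8.
  - Knoevenagel condensation of F8 with 14 (piperidinium acetate, toluene, 4 Å MS) gives the alkylidene β-ketoester F9.
  - The same class of thiourea (10 mol %, toluene, −25 °C) closes ring C to the (2S,3R) 2,3-trans flavanone tert-butyl ester F10.
  - Hydrogenolysis as in step 13 gives the 3-tert-butoxycarbonyl derivative of 19 F11.
  - p-TsOH (cat.) in toluene at 80 °C removes 2-methylpropene and CO2 to give 19.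

**Step 7.**
- What may go wrong: C-methylation of the diketonate in competition with S-methylation, or incomplete ring closure of 10.
- Fallback (oxygen in place of sulfur as leaving group): it sets out from 9 and comes back at 13.
  - The dianion of 9 (LiN(i-Pr)2) is carboxylated with CO2 to 5-[4-(benzyloxy)phenyl]-3,5-dioxopentanoic acid F12.
  - Acetic anhydride closes F12 to 6-[4-(benzyloxy)phenyl]-4-hydroxy-2H-pyran-2-one F13.
  - Methyl triflate in CH2Cl2 methylates the ring carbonyl oxygen to give 2-[4-(benzyloxy)phenyl]-6-methoxy-4H-pyran-4-one F14.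
  - F14 takes the place of 11 in step 8, with methoxide as the leaving group, and gives 13.

**Step 13.**
- What may go wrong: capture of the released formaldehyde by the electron-rich phloroglucinol rings, and over-reduction by hydrogenolysis of the benzylic C2–O1 bond.
- Fallback (two-stage deprotection without hydrogen): it sets out from 18 and comes back at 19.
  - HCl in methanol/THF at rt to 40 °C removes the BOM group, with formaldehyde leaving as dimethoxymethane, to give (2S)-5-(benzyloxy)-2-(3-{2-[4-(benzyloxy)phenyl]-5,7-dihydroxy-4-oxo-4H-chromen-8-yl}-4-methoxyphenyl)-7-methoxychroman-4-one F15.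
  - BCl3 with pentamethylbenzene in CH2Cl2 at −78 °C then removes the two benzyl groups from F15 to give 19. Neither methyl ether is peri to a carbonyl, so both should stay, and the C2–O1 bond is not exposed to reduction.

## Further compounds

F1 | step 8 | methyl 3-[4-(benzyloxy)phenyl]-3-oxopropanoate | COC(=O)CC(=O)c1ccc(OCc2ccccc2)cc1
F2 | step 8 | 2-[4-(benzyloxy)phenyl]-5,7-dihydroxy-4H-chromen-4-one | O=c1cc(-c2ccc(OCc3ccccc3)cc2)oc2cc(O)cc(O)c12
F3 | step 8 | 5,7-bis(benzyloxy)-2-[4-(benzyloxy)phenyl]-4H-chromen-4-one | O=c1cc(-c2ccc(OCc3ccccc3)cc2)oc2cc(OCc3ccccc3)cc(OCc3ccccc3)c12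
F4 | step 8 | 5,7-bis(benzyloxy)-2-[4-(benzyloxy)phenyl]-8-iodo-4H-chromen-4-one | O=c1cc(-c2ccc(OCc3ccccc3)cc2)oc2c(I)c(OCc3ccccc3)cc(OCc3ccccc3)c12
F5 | step 8 | 3-{5,7-bis(benzyloxy)-2-[4-(benzyloxy)phenyl]-4-oxo-4H-chromen-8-yl}-4-methoxybenzaldehyde | O=Cc1ccc(OC)c(-c2c(OCc3ccccc3)cc(OCc3ccccc3)c3c(=O)cc(-c4ccc(OCc5ccccc5)cc4)oc23)c1
F6 | step 8 | (E)-1-[2-(benzyloxy)-6-hydroxy-4-methoxyphenyl]-3-(3-{5,7-bis(benzyloxy)-2-[4-(benzyloxy)phenyl]-4-oxo-4H-chromen-8-yl}-4-methoxyphenyl)prop-2-en-1-one | COc1cc(O)c(C(=O)/C=C/c2ccc(OC)c(-c3c(OCc4ccccc4)cc(OCc4ccccc4)c4c(=O)cc(-c5ccc(OCc6ccccc6)cc5)oc34)c2)c(OCc2ccccc2)c1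
F7 | step 8 | (2S)-5-(benzyloxy)-2-(3-{5,7-bis(benzyloxy)-2-[4-(benzyloxy)phenyl]-4-oxo-4H-chromen-8-yl}-4-methoxyphenyl)-7-methoxychroman-4-one | COc1cc(OCc2ccccc2)c2c(c1)O[C@H](c1ccc(OC)c(-c3c(OCc4ccccc4)cc(OCc4ccccc4)c4c(=O)cc(-c5ccc(OCc6ccccc6)cc5)oc34)c1)CC2=O
F8 | step 12 | tert-butyl 3-[2-(benzyloxy)-6-hydroxy-4-methoxyphenyl]-3-oxopropanoate | COc1cc(O)c(C(=O)CC(=O)OC(C)(C)C)c(OCc2ccccc2)c1
F9 | step 12 | tert-butyl 2-[2-(benzyloxy)-6-hydroxy-4-methoxybenzoyl]-3-(3-{2-[4-(benzyloxy)phenyl]-7-(benzyloxymethoxy)-5-hydroxy-4-oxo-4H-chromen-8-yl}-4-methoxyphenyl)prop-2-enoate (olefin geometry as formed, not fixed) | COc1cc(O)c(C(=O)C(=Cc2ccc(OC)c(-c3c(OCOCc4ccccc4)cc(O)c4c(=O)cc(-c5ccc(OCc6ccccc6)cc5)oc34)c2)C(=O)OC(C)(C)C)c(OCc2ccccc2)c1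
F10 | step 12 | tert-butyl (2S,3R)-5-(benzyloxy)-2-(3-{2-[4-(benzyloxy)phenyl]-7-(benzyloxymethoxy)-5-hydroxy-4-oxo-4H-chromen-8-yl}-4-methoxyphenyl)-7-methoxy-4-oxochroman-3-carboxylate (2,3-trans) | COc1cc(OCc2ccccc2)c2c(c1)O[C@H](c1ccc(OC)c(-c3c(OCOCc4ccccc4)cc(O)c4c(=O)cc(-c5ccc(OCc6ccccc6)cc5)oc34)c1)[C@@H](C(=O)OC(C)(C)C)C2=O
F11 | step 12 | tert-butyl (2S,3R)-2-{3-[5,7-dihydroxy-2-(4-hydroxyphenyl)-4-oxo-4H-chromen-8-yl]-4-methoxyphenyl}-5-hydroxy-7-methoxy-4-oxochroman-3-carboxylate | COc1cc(O)c2c(c1)O[C@H](c1ccc(OC)c(-c3c(O)cc(O)c4c(=O)cc(-c5ccc(O)cc5)oc34)c1)[C@@H](C(=O)OC(C)(C)C)C2=O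
F12 | step 7 | 5-[4-(benzyloxy)phenyl]-3,5-dioxopentanoic acid | OC(=O)CC(=O)CC(=O)c1ccc(OCc2ccccc2)cc1
F13 | step 7 | 6-[4-(benzyloxy)phenyl]-4-hydroxy-2H-pyran-2-one | O=c1cc(O)cc(-c2ccc(OCc3ccccc3)cc2)o1
F14 | step 7 | 2-[4-(benzyloxy)phenyl]-6-methoxy-4H-pyran-4-one | COc1cc(=O)cc(-c2ccc(OCc3ccccc3)cc2)o1
F15 | step 13 | (2S)-5-(benzyloxy)-2-(3-{2-[4-(benzyloxy)phenyl]-5,7-dihydroxy-4-oxo-4H-chromen-8-yl}-4-methoxyphenyl)-7-methoxychroman-4-one | COc1cc(OCc2ccccc2)c2c(c1)O[C@H](c1ccc(OC)c(-c3c(O)cc(O)c4c(=O)cc(-c5ccc(OCc6ccccc6)cc5)oc34)c1)CC2=O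
A1 | alternative 1 | 4-hydroxy-6-[(E)-4-(3-{5,7-bis(benzyloxy)-2-[4-(benzyloxy)phenyl]-4-oxo-4H-chromen-8-yl}-4-methoxyphenyl)-2-oxobut-3-en-1-yl]-2H-pyran-2-one | O=C(Cc1cc(O)cc(=O)o1)/C=C/c1ccc(OC)c(-c3c(OCc6ccccc6)cc(OCc6ccccc6)c4c(=O)cc(-c5ccc(OCc6ccccc6)cc5)oc34)c1
A2 | alternative 1 | (E)-3-(3-{5,7-bis(benzyloxy)-2-[4-(benzyloxy)phenyl]-4-oxo-4H-chromen-8-yl}-4-methoxyphenyl)-1-(2,4,6-trihydroxyphenyl)prop-2-en-1-one | O=C(/C=C/c1ccc(OC)c(-c3c(OCc6ccccc6)cc(OCc6ccccc6)c4c(=O)cc(-c5ccc(OCc6ccccc6)cc5)oc34)c1)c1c(O)cc(O)cc1O
A3 | alternative 2 | tert-butyl 2-[2-(benzyloxy)-6-hydroxy-4-methoxybenzoyl]-3-(3-{5,7-bis(benzyloxy)-2-[4-(benzyloxy)phenyl]-4-oxo-4H-chromen-8-yl}-4-methoxyphenyl)prop-2-enoate (olefin geometry not fixed) | COc1cc(O)c(C(=O)C(=Cc2ccc(OC)c(-c3c(OCc6ccccc6)cc(OCc6ccccc6)c4c(=O)cc(-c5ccc(OCc6ccccc6)cc5)oc34)c2)C(=O)OC(C)(C)C)c(OCc2ccccc2)c1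
A4 | alternative 2 | tert-butyl (2S,3R)-5-(benzyloxy)-2-(3-{5,7-bis(benzyloxy)-2-[4-(benzyloxy)phenyl]-4-oxo-4H-chromen-8-yl}-4-methoxyphenyl)-7-methoxy-4-oxochroman-3-carboxylate (2,3-trans) | COc1cc(OCc2ccccc2)c2c(c1)O[C@H](c1ccc(OC)c(-c3c(OCc6ccccc6)cc(OCc6ccccc6)c4c(=O)cc(-c5ccc(OCc6ccccc6)cc5)oc34)c1)[C@@H](C(=O)OC(C)(C)C)C2=O
A5 | alternative 3 | (1R,3S)-1-[2-(benzyloxy)-6-bromo-4-methoxyphenyl]-3-(3-{5,7-bis(benzyloxy)-2-[4-(benzyloxy)phenyl]-4-oxo-4H-chromen-8-yl}-4-methoxyphenyl)propane-1,3-diol | COc1cc(Br)c([C@H](O)C[C@H](O)c2ccc(OC)c(-c3c(OCc6ccccc6)cc(OCc6ccccc6)c4c(=O)cc(-c5ccc(OCc6ccccc6)cc5)oc34)c2)c(OCc2ccccc2)c1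
A6 | alternative 3 | (2S,4R)-5-(benzyloxy)-2-(3-{5,7-bis(benzyloxy)-2-[4-(benzyloxy)phenyl]-4-oxo-4H-chromen-8-yl}-4-methoxyphenyl)-7-methoxychroman-4-ol (2,4-trans) | COc1cc(OCc2ccccc2)c2c(c1)O[C@H](c1ccc(OC)c(-c3c(OCc6ccccc6)cc(OCc6ccccc6)c4c(=O)cc(-c5ccc(OCc6ccccc6)cc5)oc34)c1)C[C@H]2O
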